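(All constants stand for no real mixture; the flask was simulated.)

The target reaches the flask through the intermediate, so the quick number you want is how much intermediate still stands at the end of the run.

    intermediate → target (k1 = 1.36 × 10⁻⁴ min⁻¹)
    starting material + coupling partner → intermediate + by-product (k2 = 0.0143 M⁻¹ min⁻¹)
    target ⇌ isomer of the product (K3 = 1.0, k3 = 7.59 × 10⁻⁵ min⁻¹)
    coupling partner → decomposition product (k4 = 4.73 × 10⁻⁷ min⁻¹)

the same everywhere: starting material 0.050 M; time 8.0 d
- zeta: coupling partner 0.0400 M
- alpha: coupling partner 0.0600 M
- epsilon: coupling partner 0.100 M
- gamma: coupling partner 0.150 M
- theta: coupling partner 0.250 M

- "hardly changes" means that all values lie within two and a half points (for a concentration: within two and a half percent of the largest)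
- run time (zeta): 8.0 d
- a step back or a flat step of under half a point counts as no turn

* amount of intermediate at the end, in percent of the starting material charged for zeta, alpha, epsilon, gamma, theta, in this order
* the shape of the row from first to last (falls all the way / hardly changes / rises, then falls / falls, then rises / rises all the way)

**Your hunch.** You expect the intermediate to climb with the coupling partner, and at the lean end we agree. In zeta the coupling partner is the limiting reagent, 0.0400 M against 0.050 M of starting material. Its decomposition half-life of 1020 d far exceeds the 8.0 d run, so at most 80.0 % of the starting material can couple.

**Survival factor.** Excess has its price: at a fixed run time, intermediate formed earlier stands longer in the flask and has longer to decay. Over the run, exp(−1.36 × 10⁻⁴ min⁻¹ × 8.0 d) comes to 20.9 %; we carry this as the survival factor, the share of intermediate formed at the very start that still stands at the end. Multiplying it by the coupled ceiling gives the instant-coupling line: 16.7 % for zeta, lower than the 20.9 % of the flasks where starting material is limiting.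

**Our number.** Theta is pseudo-first-order in starting material, with the coupling partner treated as constant, and its coupling constant of 0.00358 min⁻¹ is 26.3 times the decay constant. Intermediate made later has had less time to decay, and the consecutive first-order solution multiplies the survival factor by 1.04, giving 21.7 %. We reckon no such figure for the leaner flasks, where the coupling partner stands in smaller excess, but we commit to a row that rises from zeta to alpha and then sinks towards that figure.

**The forecast.** It gives 22.5 %, 27.6 %, 24.1 %, 22.6 % and 21.8 %, a row that rises, then falls, and beyond a slight excess it says “the coupling finishes early and the intermediate has longer to decay”. Its theta figure stands a little above our 21.7 %.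

**The flasks.** They give 22.5 %, 27.5 %, 24.1 %, 22.6 % and 21.8 %, a row that rises, then falls, turning at 0.060 M. In zeta at 0.814 d, the starting material's coupling half-life of 1.6 d is shorter than the intermediate's 3.54 d, and the intermediate is being made 3.92 times faster than it is used up. Against the carried survival factor, zeta ends at 1.35 times its instant-coupling line, while theta ends at 1.04 times the factor itself.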